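The route (guaiane numbering) rests on reading C3, the unsubstituted methylene of the five-membered ring C1–C5, as carbon monoxide. An allenic Pauson–Khand reaction of an acyclic allene-yne that already carries C6, C7 and C8 forms C1–C5, C2–C3 and C3–C4 in one operation. It closes the seven- and the five-membered ring and leaves the inner allene bond as the tetrasubstituted C1=C10 alkene, while the methyl alkyne supplies C4 and C15. The C3 carbonyl is then spent: its tosylhydrazone relays hydrogen to C5 by allylic diazene rearrangement and shifts the alkene to C3=C4 for Markovnikov hydration at C4. Site-selective esterification ends the synthesis.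

Key step: step 8

Remark on numbering: C1 (sp2) and C5 are the ring-fusion carbons. C2–C4 complete the five-membered ring and C6–C10 the seven-membered ring. C11–C13 are the isopropyl group on C7, C14 is the methyl on C10, and C15 is the methyl on C4. β is the face of the bicycle that carries O6 (and, in the target, H5, the 4-OH and the isopropyl group). α is the opposite face (O8, C15).
Assumption: 6, 10 (solution in THF) and 23 are bought as such.

Step 1
Reactants: 1 but-2-yn-1-ol; 2 triethyl orthoacetate
Product: 4 ethyl 3-methylpenta-3,4-dienoate, via ketene acetal 3 (not isolated)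
Conditions: 2 (excess, neat), EtCO2H (cat.), 140 °C, EtOH distilled off
Reagents that add atoms: none
Why: Johnson–Claisen (orthoester Claisen) rearrangement: acid-catalysed exchange gives ketene acetal 3, whose [3,3] shift across the propargylic triple bond is a known entry to β-allenic esters, here the C8–C9–C10(C14)=C1=C2 unit.

Step 2
Reactants: 4 ethyl 3-methylpenta-3,4-dienoate
Product: 5 3-methylpenta-3,4-dienal
Conditions: i-Bu2AlH (1.05 equiv), CH2Cl2, −78 °C; aq. potassium sodium tartrate; used at once as a cold solution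
Reagents that add atoms: none
Why: Partial reduction of an ester with i-Bu2AlH stops at the aldehyde level at −78 °C, and the cold, near-neutral work-up keeps the β-allenic aldehyde from slipping into conjugation.

Step 3
Reactants: 6 (R)-4-benzyl-3-(3-methylbutanoyl)-1,3-oxazolidin-2-one; 5 3-methylpenta-3,4-dienal
Product: 8 (R)-4-benzyl-3-[(2R,3S)-3-hydroxy-5-methyl-2-(propan-2-yl)hepta-5,6-dienoyl]-1,3-oxazolidin-2-one, via boron enolate 7 (not isolated)
Conditions: Bu2BOTf, Et3N, CH2Cl2, −78 → 0 °C; 5, −78 → 0 °C; aq. NaH2PO4/Na2HPO4 (pH 7), MeOH, 30% H2O2, 0 °C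
Reagents that add atoms: none
Why: Evans syn aldol reaction: the (Z)-boron enolate 7 adds through a closed Zimmerman–Traxler chair on the enolate face left open by the benzyl group of the (R)-auxiliary, which sets C7 (R) and C8 (S) in one event.

Step 4
Reactants: 8 aldol adduct
Product: 9 (2R,3S)-3-hydroxy-N-methoxy-N,5-dimethyl-2-(propan-2-yl)hepta-5,6-dienamide
Conditions: MeNH(OMe)·HCl, AlMe3, CH2Cl2, −10 °C → rt; aq. potassium sodium tartrate
Reagents that add atoms: N,O-dimethylhydroxylamine hydrochloride, CNOC.Cl
Why: Weinreb transamidation with the aluminium amide made in the flask, in which the free C8 hydroxyl binds aluminium and steers attack to the exocyclic imide carbonyl, so the hindered acyl group is released without touching C7 or C8.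

Step 5
Reactants: 9 Weinreb amide; 10 prop-1-yn-1-ylmagnesium bromide
Product: 11 (5R,6S)-6-hydroxy-8-methyl-5-(propan-2-yl)deca-8,9-dien-2-yn-4-one
Conditions: 10 (3.5 equiv), THF, −20 → 0 °C; inverse quench into cold aq. NaHSO4
Reagents that add atoms: none
Why: Weinreb ketone synthesis: after deprotonation of the hydroxyl the alkynyl Grignard reagent acylates only once at an N-methoxy-N-methyl amide, and the cold acidic inverse quench keeps the released amine from adding to the ynone and suppresses retro-aldol cleavage.

Step 6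
Reactants: 11 β-hydroxy ynone
Product: 12 (4R,5R,6S)-8-methyl-5-(propan-2-yl)deca-8,9-dien-2-yne-4,6-diol
Conditions: Me4NBH(OAc)3, MeCN–AcOH (1:1), −30 °C
Reagents that add atoms: none
Why: Evans–Saksena reduction: the borohydride exchanges an acetate for the C8 hydroxyl and delivers hydride intramolecularly through a chair transition state, which gives the 1,3-anti diol and so sets C6 (R).

Step 7
Reactants: 12 anti-diol
Product: 13 (4R,5R,6S)-4,6-bis(tert-butyldimethylsilyloxy)-8-methyl-5-(propan-2-yl)deca-8,9-dien-2-yne
Conditions: TBSOTf (2.5 equiv), 2,6-lutidine, CH2Cl2, 0 °C → rt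
Reagents that add atoms: tert-butyldimethylsilyl trifluoromethanesulfonate (TBSOTf), CC(C)(C)[Si](C)(C)OS(=O)(=O)C(F)(F)F
Why: Silylation of hindered secondary alcohols with a silyl triflate and a non-nucleophilic base gives two ethers that are inert to rhodium carbonyls, and the bulky C6 ether later shields the β face.

Step 8
Reactants: 13 bis-silylated allene-yne; 14 carbon monoxide
Product: 16 6β,8α-bis(tert-butyldimethylsilyloxy)-7αH-guaia-1(10),4-dien-3-one, via rhodacyclopentene 15 (not isolated)
Conditions: [Rh(CO)2Cl]2 (10 mol %), CO (1 atm), toluene (0.01 M), 110 °C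
Reagents that add atoms: none
Why: Allenic Pauson–Khand reaction, a formal [2+2+1] cycloaddition: monovalent rhodium binds the C4≡C5 alkyne and the distal C1=C2 bond of the allene and couples them oxidatively to rhodacyclopentene 15 (trivalent rhodium, new C1–C5 bond), CO (14) inserts into a Rh–C bond, and reductive elimination leaves the carbonyl carbon C3 bonded to C2 and to C4. The closest known reaction type is the [Rh(CO)2Cl]2-catalysed cyclocarbonylation of allene-ynes that have a four-atom tether, which gives bicyclo[5.3.0]deca-1,7-dien-9-ones, among them guaiane-type dienones. The seven-membered ring (C1, C5 to C10) closes in the oxidative cyclometallation, in which the alkyne carbon C5 bonds to the central allene carbon C1, and the five-membered ring (C1 to C5) closes by CO insertion and C–C reductive elimination. No stereocentre is formed: C6, C7 and C8 are spectators, and the proximal allene bond is left as the C1=C10 alkene, whose geometry is fixed by the ring. The step needs distal over proximal allene selectivity, secured by the rhodium carbonyl catalyst and by the methyl group on C10, and it needs carbonylation to outrun Alder-ene isomerisation and thermal [2+2] addition, secured by the lack of any β-hydrogen next to the Rh–C2 bond (C1 is fully substituted), by the CO atmosphere and by high dilution. Silyl ethers are chosen for O6 and O8 because a propargylic ester could suffer acyloxy migration on rhodium.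

Step 9
Reactants: 16 dienone
Product: 17 (E)-tosylhydrazone of 16
Conditions: TsNHNH2, AcOH (cat.), EtOH, 60 °C
Reagents that add atoms: 4-methylbenzenesulfonohydrazide (TsNHNH2), Cc1ccc(cc1)S(=O)(=O)NN
Why: Condensation of a ketone with a sulfonyl hydrazide, in which C3 is the only carbonyl carbon and the N–N bond settles anti to the C15 methyl group.

Step 10
Reactants: 17 tosylhydrazone
Product: 19 6β,8α-bis(tert-butyldimethylsilyloxy)-5βH,7αH-guaia-1(10),3-diene, via allylic diazene 18 (not isolated)
Conditions: catecholborane, CHCl3, −10 → 0 °C; NaOAc·3H2O, 65 °C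
Reagents that add atoms: none
Why: Reductive 1,3-transposition of an enone tosylhydrazone (allylic diazene rearrangement): catecholborane should attack C3 from the α face because the pseudoaxial C6 silyl ether covers the β face, loss of sulfinate gives the β-diazene 18, and its suprafacial retro-ene loss of N2 hands hydrogen to the β face of C5, which sets C5 (R), erases the C3 oxygen and moves the alkene to C3=C4.

Step 11
Reactants: 19 diene
Product: 21 6β,8α-bis(tert-butyldimethylsilyloxy)-5βH,7αH-guai-1(10)-en-4β-ol, via hydroperoxide 20 (not isolated)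
Conditions: Co(acac)2 (20 mol %), PhSiH3, O2 (1 atm), THF, 0 °C → rt; then PPh3
Reagents that add atoms: dioxygen, O=O
Why: Mukaiyama hydration (cobalt-hydride hydrogen-atom transfer): hydrogen should add to C3 of the trisubstituted alkene faster than to the shielded tetrasubstituted C1=C10 bond, and the planar tertiary C4 radical should capture O2 anti to the C5–C6 bond, on the face of H5, which sets C4 (S) after reduction of hydroperoxide 20 by PPh3.

Step 12
Reactants: 21 bis-silyl ether
Product: 22 5βH,7αH-guai-1(10)-ene-4β,6β,8α-triol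
Conditions: Bu4NF, THF, 50 °C
Reagents that add atoms: none
Why: Fluoride-mediated cleavage of silyl ethers is driven by the Si–F bond, no base-sensitive group is present, and the tertiary alcohol and the alkene are inert.

Step 13
Reactants: 22 triol; 23 angelic acid [(Z)-2-methylbut-2-enoic acid]
Product: 25 8α-angeloyloxy-5βH,7αH-guai-1(10)-ene-4β,6β-diol, via mixed anhydride 24 (not isolated)
Conditions: 23 (1.1 equiv), 2,4,6-Cl3C6H2COCl, Et3N, toluene, rt; then 22, toluene, 80 °C
Reagents that add atoms: none
Why: Yamaguchi-type esterification through mixed anhydride 24 without a nucleophilic catalyst is known to keep the (Z)-geometry of angelates, and the C8 hydroxyl, next to the C9 methylene, should react before the C6 hydroxyl, which lies between two tertiary carbons and is hydrogen-bonded to the syn C4 hydroxyl, and before the tertiary C4 hydroxyl.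

Step 14
Reactants: 25 mono-angelate
Product: 26 6β-acetoxy-8α-angeloyloxy-5βH,7αH-guai-1(10)-en-4β-ol, the (4S,5R,6R,7R,8S) target CNP0258590.1
Conditions: Ac2O, pyridine, 4-(dimethylamino)pyridine (cat.), CH2Cl2, rt
Reagents that add atoms: acetic anhydride, CC(=O)OC(C)=O
Why: Acetylation catalysed by 4-(dimethylamino)pyridine brings the small acetyl group onto the hindered secondary C6 hydroxyl at room temperature, whereas the tertiary C4 hydroxyl does not react and no stereocentre is touched.

Compound list
1 | but-2-yn-1-ol | CC#CCO | starting material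
2 | triethyl orthoacetate | CCOC(C)(OCC)OCC | starting material
3 | 1-(but-2-yn-1-yloxy)-1-ethoxyethene (mixed ketene acetal, not isolated) | C=C(OCC)OCC#CC | intermediate
4 | ethyl 3-methylpenta-3,4-dienoate | CCOC(=O)CC(C)=C=C | intermediate
5 | 3-methylpenta-3,4-dienal | O=CCC(C)=C=C | intermediate
6 | (R)-4-benzyl-3-(3-methylbutanoyl)-1,3-oxazolidin-2-one | CC(C)CC(=O)N1[C@H](Cc2ccccc2)COC1=O | starting material
7 | (Z)-dibutylboron enolate of 6 (not isolated) | CC(C)/C=C(\OB(CCCC)CCCC)N1[C@H](Cc2ccccc2)COC1=O | intermediate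
8 | (R)-4-benzyl-3-[(2R,3S)-3-hydroxy-5-methyl-2-(propan-2-yl)hepta-5,6-dienoyl]-1,3-oxazolidin-2-one | C=C=C(C)C[C@H](O)[C@@H](C(C)C)C(=O)N1[C@H](Cc2ccccc2)COC1=O | intermediate
9 | (2R,3S)-3-hydroxy-N-methoxy-N,5-dimethyl-2-(propan-2-yl)hepta-5,6-dienamide | C=C=C(C)C[C@H](O)[C@@H](C(C)C)C(=O)N(C)OC | intermediate
10 | prop-1-yn-1-ylmagnesium bromide | CC#C[Mg]Br | starting material
11 | (5R,6S)-6-hydroxy-8-methyl-5-(propan-2-yl)deca-8,9-dien-2-yn-4-one | C=C=C(C)C[C@H](O)[C@@H](C(C)C)C(=O)C#CC | intermediate
12 | (4R,5R,6S)-8-methyl-5-(propan-2-yl)deca-8,9-dien-2-yne-4,6-diol | C=C=C(C)C[C@H](O)[C@@H](C(C)C)[C@@H](O)C#CC | intermediate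
13 | (4R,5R,6S)-4,6-bis(tert-butyldimethylsilyloxy)-8-methyl-5-(propan-2-yl)deca-8,9-dien-2-yne | C=C=C(C)C[C@H](O[Si](C)(C)C(C)(C)C)[C@@H](C(C)C)[C@@H](O[Si](C)(C)C(C)(C)C)C#CC | intermediate
14 | carbon monoxide | [C-]#[O+] | starting material
15 | rhodacyclopentene, Rh bonded to C2 and C4 (further CO ligands not drawn, not isolated) | CC(C)(C)[Si](C)(C)O[C@H]1CC(C)=C2C[Rh](Cl)C(C)=C2[C@H](O[Si](C)(C)C(C)(C)C)[C@@H]1C(C)C | intermediate
16 | 6β,8α-bis(tert-butyldimethylsilyloxy)-7αH-guaia-1(10),4-dien-3-one (6R,7R,8S) | CC(C)(C)[Si](C)(C)O[C@H]1CC(C)=C2CC(=O)C(C)=C2[C@H](O[Si](C)(C)C(C)(C)C)[C@@H]1C(C)C | intermediate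
17 | (E)-tosylhydrazone of 16 | CC(C)(C)[Si](C)(C)O[C@H]1CC(C)=C2C/C(=N\NS(=O)(=O)c3ccc(C)cc3)C(C)=C2[C@H](O[Si](C)(C)C(C)(C)C)[C@@H]1C(C)C | intermediate
18 | 3β-diazenyl-6β,8α-bis(tert-butyldimethylsilyloxy)-7αH-guaia-1(10),4-diene (not isolated) | CC(C)(C)[Si](C)(C)O[C@H]1CC(C)=C2C[C@H](N=N)C(C)=C2[C@H](O[Si](C)(C)C(C)(C)C)[C@@H]1C(C)C | intermediate
19 | 6β,8α-bis(tert-butyldimethylsilyloxy)-5βH,7αH-guaia-1(10),3-diene | CC(C)(C)[Si](C)(C)O[C@H]1CC(C)=C2CC=C(C)[C@H]2[C@H](O[Si](C)(C)C(C)(C)C)[C@@H]1C(C)C | intermediate
20 | 4β-hydroperoxy-6β,8α-bis(tert-butyldimethylsilyloxy)-5βH,7αH-guai-1(10)-ene (not isolated) | CC(C)(C)[Si](C)(C)O[C@H]1CC(C)=C2CC[C@](C)(OO)[C@H]2[C@H](O[Si](C)(C)C(C)(C)C)[C@@H]1C(C)C | intermediate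
21 | 6β,8α-bis(tert-butyldimethylsilyloxy)-5βH,7αH-guai-1(10)-en-4β-ol | CC(C)(C)[Si](C)(C)O[C@H]1CC(C)=C2CC[C@](C)(O)[C@H]2[C@H](O[Si](C)(C)C(C)(C)C)[C@@H]1C(C)C | intermediate
22 | 5βH,7αH-guai-1(10)-ene-4β,6β,8α-triol | O[C@H]1CC(C)=C2CC[C@](C)(O)[C@H]2[C@H](O)[C@@H]1C(C)C | intermediate
23 | angelic acid, (Z)-2-methylbut-2-enoic acid | C/C=C(/C)C(=O)O | starting material
24 | angelic 2,4,6-trichlorobenzoic anhydride (not isolated) | C/C=C(/C)C(=O)OC(=O)c1c(Cl)cc(Cl)cc1Cl | intermediate
25 | 8α-angeloyloxy-5βH,7αH-guai-1(10)-ene-4β,6β-diol | C/C=C(/C)C(=O)O[C@H]1CC(C)=C2CC[C@](C)(O)[C@H]2[C@H](O)[C@@H]1C(C)C | intermediate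
26 | 6β-acetoxy-8α-angeloyloxy-5βH,7αH-guai-1(10)-en-4β-ol, (4S,5R,6R,7R,8S), CNP0258590.1 | C/C=C(/C)C(=O)O[C@H]1CC(C)=C2CC[C@](C)(O)[C@H]2[C@H](OC(C)=O)[C@@H]1C(C)C | target

Total step count: 14. Longest linear sequence: 14 steps (1 → 26).

Steps most likely to fail

Step 10.
- What may go wrong: hydride delivery to C3 of 17 relies on a remote steric bias. Poor facial discrimination there would be copied into C5 by the retro-ene step. The hindered hydrazone may also be reduced only sluggishly.
- Fallback: it sets out from 16 and replaces substrate control by reagent control plus a stereospecific substitution.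
- Corey–Bakshi–Shibata reduction with (S)-1-methyl-3,3-diphenyltetrahydro-1H,3H-pyrrolo[1,2-c][1,3,2]oxazaborole and BH3·SMe2 should give the 3α-allylic alcohol F1.
- Mitsunobu displacement of F1 with 2-nitrobenzenesulfonohydrazide (PPh3, diethyl azodicarboxylate, THF, −30 °C) inverts C3 to the 3β-sulfonylhydrazine F2.
- On warming to room temperature F2 loses the sulfinic acid to give diazene 18, so the fallback comes back to the route at 19.

Step 11.
- What may go wrong: hydrogen abstraction at the doubly allylic C2 and C5 positions, isomerisation of the skipped diene into conjugation, competing reaction at C1=C10, or a weak facial preference in the capture of oxygen.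
- Fallback: it sets out from 19 and replaces the radical hydration by a polar one.
- Oxymercuration with Hg(OAc)2 in THF–H2O is very slow at tetrasubstituted alkenes.
- Water should enter at C4 anti to the C5–C6 bond while mercury sits on the remote α face of C3. This gives the 3α-acetoxymercurio-4β-alcohol F3.
- Reductive demercuration of F3 (NaBH4, aq. NaOH) comes back to the route at 21.

Step 13.
- What may go wrong: the site selectivity between the two secondary hydroxyl groups may erode at the temperature that angeloylation needs. That would lead to acylation at O6 or to double acylation.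
- Fallback: it sets out from 22 and uses a temporary ring.
- Only the syn-1,3 pair O4/O6 can be bridged. PhB(OH)2 (toluene, molecular sieves 4 Å) should therefore give the cyclic 4,6-phenylboronate F4, which leaves the C8 hydroxyl as the only free one.
- Acylation of F4 with mixed anhydride 24 (toluene, 80 °C) gives the boronate angelate F5.
- Transesterification of F5 with pinacol at room temperature frees O4 and O6 and comes back to the route at 25.

Further compounds
F1 | step 10 | 3α-hydroxy-6β,8α-bis(tert-butyldimethylsilyloxy)-7αH-guaia-1(10),4-diene | CC(C)(C)[Si](C)(C)O[C@H]1CC(C)=C2C[C@@H](O)C(C)=C2[C@H](O[Si](C)(C)C(C)(C)C)[C@@H]1C(C)C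
F2 | step 10 | N-(6β,8α-bis(tert-butyldimethylsilyloxy)-7αH-guaia-1(10),4-dien-3β-yl)-2-nitrobenzenesulfonohydrazide | CC(C)(C)[Si](C)(C)O[C@H]1CC(C)=C2C[C@H](N(N)S(=O)(=O)c3ccccc3[N+](=O)[O-])C(C)=C2[C@H](O[Si](C)(C)C(C)(C)C)[C@@H]1C(C)C
F3 | step 11 | 3α-(acetoxymercurio)-6β,8α-bis(tert-butyldimethylsilyloxy)-5βH,7αH-guai-1(10)-en-4β-ol | CC(C)(C)[Si](C)(C)O[C@H]1CC(C)=C2C[C@@H]([Hg]OC(C)=O)[C@](C)(O)[C@H]2[C@H](O[Si](C)(C)C(C)(C)C)[C@@H]1C(C)C
F4 | step 13 | cyclic 4β,6β-phenylboronate of triol 22 (free 8α-OH) | O[C@H]1CC(C)=C2CC[C@](C)(O3)[C@H]2[C@H](OB3c4ccccc4)[C@@H]1C(C)C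
F5 | step 13 | cyclic 4β,6β-phenylboronate of 25 (8α-angelate) | C/C=C(/C)C(=O)O[C@H]1CC(C)=C2CC[C@](C)(O3)[C@H]2[C@H](OB3c4ccccc4)[C@@H]1C(C)C
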